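**Strategy.** Everything rests on disconnecting C2 twice at once: the C1–C2 bond and the C2 O–acetyl bond. The feature used is that C2 is an acetoxy-bearing secondary carbon flanked by the benzylic C1 methylene on the benzene ring (ring A) and the C3 methylene, i.e. the adduct carbon of an aldehyde, an acyl bromide and a benzyl nucleophile. In one pot, aldehyde 7 (C8 hydroxyl as TIPS ether, S centre bought with (S)-oct-1-yn-3-ol) and acetyl bromide give a racemic 1-bromoalkyl acetate that a chiral catalyst made from NiBr2·dme and a bis(oxazoline) couples with the TIPS-protected benzylzinc bromide 12, setting C2 as R. One fluoride step then unveils the target.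

Key step: step 9

Remark: the sense of induction of a given bis(oxazoline) enantiomer with a benzylic zinc partner cannot be predicted; it is assumed that one of the two available ligand enantiomers delivers 2R, to be fixed in a model run with hexanal.

Step 1
Reactants: 1 (S)-oct-1-yn-3-ol
Product: 2 (S)-triisopropyl(oct-1-yn-3-yloxy)silane
Conditions: TIPSCl, imidazole, DMAP (cat.), DMF, rt
Reagents that add atoms: triisopropylsilyl chloride, CC(C)[Si](Cl)(C(C)C)C(C)C
Why: Imidazole-promoted silyl ether formation occurs at oxygen without touching the carbinol stereocentre, and the bulky TIPS group is chosen because it must later survive aqueous acid and acetyl bromide.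

Step 2
Reactants: 2 (S)-triisopropyl(oct-1-yn-3-yloxy)silane; 3 2-(3-bromopropyl)-1,3-dioxolane
Product: 5 2-[(6S)-6-(triisopropylsilyloxy)undec-4-yn-1-yl]-1,3-dioxolane, via lithium acetylide 4 (not isolated)
Conditions: n-BuLi, THF, −78 °C; then 3, DMPU, −78 °C → rt
Reagents that add atoms: none
Why: Acetylide alkylation (SN2), in which the DMPU-activated lithium acetylide displaces bromide from the unbranched primary bromide while the silyl ether and the dioxolane are inert to base.

Step 3
Reactants: 5 2-[(6S)-6-(triisopropylsilyloxy)undec-4-yn-1-yl]-1,3-dioxolane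
Product: 6 2-[(6S)-6-(triisopropylsilyloxy)undecyl]-1,3-dioxolane
Conditions: H2 (1 atm), 5% Pt/C, EtOAc, rt
Reagents that add atoms: none
Why: Heterogeneous catalytic hydrogenation saturates the alkyne, and platinum is preferred to palladium because it causes little double-bond migration or C–O hydrogenolysis at the intermediate allylic ether, so the S centre and the silyl ether should be retained.

Step 4
Reactants: 6 2-[(6S)-6-(triisopropylsilyloxy)undecyl]-1,3-dioxolane
Product: 7 (S)-7-(triisopropylsilyloxy)dodecanal
Conditions: 2 M aq HCl/THF (1:4), rt; used without storage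
Reagents that add atoms: water, O
Why: Acid-catalysed acetal hydrolysis frees the aldehyde, while the hindered secondary TIPS ether is stable to dilute aqueous acid at room temperature.

Step 5
Reactants: 8 methyl 3-hydroxy-5-methoxybenzoate
Product: 9 methyl 3-methoxy-5-(triisopropylsilyloxy)benzoate
Conditions: TIPSCl, imidazole, DMF, rt
Reagents that add atoms: triisopropylsilyl chloride, CC(C)[Si](Cl)(C(C)C)C(C)C
Why: Phenol silylation (silyl ether formation) masks the acidic O–H that would quench the later organozinc reagent, and the methyl ester is untouched.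

Step 6
Reactants: 9 methyl 3-methoxy-5-(triisopropylsilyloxy)benzoate
Product: 10 [3-methoxy-5-(triisopropylsilyloxy)phenyl]methanol
Conditions: i-Bu2AlH (2.5 equiv), CH2Cl2, −78 → 0 °C; aq potassium sodium tartrate
Reagents that add atoms: none
Why: Ester reduction to the primary alcohol with a dialkylaluminium hydride at low temperature leaves the aryl silyl ether intact.

Step 7
Reactants: 10 [3-methoxy-5-(triisopropylsilyloxy)phenyl]methanol
Product: 11 [3-(bromomethyl)-5-methoxyphenoxy]triisopropylsilane
Conditions: CBr4, PPh3, CH2Cl2, 0 °C
Reagents that add atoms: carbon tetrabromide, BrC(Br)(Br)Br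
Why: The Appel reaction converts the benzylic alcohol to the bromide under neutral conditions that do not cleave the aryl silyl ether.

Step 8
Reactants: 11 [3-(bromomethyl)-5-methoxyphenoxy]triisopropylsilane
Product: 12 3-methoxy-5-(triisopropylsilyloxy)benzylzinc bromide (THF solution containing LiCl, titrated with iodine)
Conditions: Zn dust (activated with BrCH2CH2Br, TMSCl), LiCl, THF, 0 °C → rt, slow addition of 11
Reagents that add atoms: zinc, [Zn]
Why: Oxidative insertion of LiCl-activated zinc into the benzylic C–Br bond gives the benzylzinc bromide, with slow addition at 0 °C limiting Wurtz homocoupling and both aryl ethers inert.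

Step 9
Reactants: 7 (S)-7-(triisopropylsilyloxy)dodecanal; 13 acetyl bromide; 12 3-methoxy-5-(triisopropylsilyloxy)benzylzinc bromide
Product: 15 (2R,8S)-1-[3-methoxy-5-(triisopropylsilyloxy)phenyl]-8-(triisopropylsilyloxy)tridecan-2-yl acetate, via 1-bromoalkyl acetate 14 (not isolated)
Conditions: (i) 13 (1.05 equiv), CH2Cl2, −20 → 0 °C, then volatiles off in vacuo; (ii) NiBr2·dme (10 mol%), chiral bis(oxazoline) ligand (Ph-BOX type, 12 mol%, enantiomer giving 2R), 12 (1.4 equiv, slow addition), THF, −25 °C
Reagents that add atoms: none
Why: Proposed new method: the carbonyl oxygen of 7 is acylated by acetyl bromide and bromide adds to the resulting acyloxycarbenium ion, giving 14 as both C1 epimers; the monovalent nickel complex L*NiBr (L* = the bis(oxazoline)) then abstracts bromine to leave a planar 1-acetoxyalkyl radical, the benzylnickel species formed by transmetalation from 12 captures it, and reductive elimination from trivalent nickel makes the C1–C2 bond. The closest known reaction type is the nickel-catalysed enantioconvergent Negishi coupling of racemic 1-bromoalkyl esters, generated in situ from unbranched aldehydes and acyl bromides, with primary alkylzinc halides; a benzylic zinc partner has not been shown there, but it transmetalates readily to nickel and its nickel complex has no β-hydrogen to lose. No ring is formed. The new stereocentre C2 is set under ligand control at the radical-capture and reductive-elimination stage, both epimers of 14 converging on one product, and the ligand enantiomer is chosen for 2R because the silylated C8 centre is six bonds away and cannot bias the outcome. The step needs catalyst-controlled enantioselectivity and preference for the nickel pathway over direct ionic substitution of 14 or acylation of 12; the substrate helps through the acetoxy carbonyl beside the radical carbon, which gives the catalyst a second binding point, and through its unbranched chain, while removal of excess acetyl bromide, low temperature and slow addition of 12 hold back the background reactions.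

Step 10
Reactants: 15 (2R,8S)-1-[3-methoxy-5-(triisopropylsilyloxy)phenyl]-8-(triisopropylsilyloxy)tridecan-2-yl acetate
Product: 16 (2R,8S)-8-hydroxy-1-(3-hydroxy-5-methoxyphenyl)tridecan-2-yl acetate
Conditions: HF·pyridine (excess), pyridine, THF, 0 °C → rt (polypropylene vessel)
Reagents that add atoms: none
Why: Fluoride-mediated desilylation cleaves both the aryl and the secondary alkyl Si–O bonds, whereas the acetate is stable to this buffered acidic fluoride source and no stereocentre is touched.

**Compound list**

1 | (S)-oct-1-yn-3-ol | CCCCC[C@H](O)C#C | starting material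
2 | (S)-triisopropyl(oct-1-yn-3-yloxy)silane | CCCCC[C@H](O[Si](C(C)C)(C(C)C)C(C)C)C#C | intermediate
3 | 2-(3-bromopropyl)-1,3-dioxolane | BrCCCC1OCCO1 | starting material
4 | lithium (S)-3-(triisopropylsilyloxy)oct-1-yn-1-ide | CCCCC[C@H](O[Si](C(C)C)(C(C)C)C(C)C)C#C[Li] | intermediate (not isolated)
5 | 2-[(6S)-6-(triisopropylsilyloxy)undec-4-yn-1-yl]-1,3-dioxolane | CCCCC[C@H](O[Si](C(C)C)(C(C)C)C(C)C)C#CCCCC1OCCO1 | intermediate
6 | 2-[(6S)-6-(triisopropylsilyloxy)undecyl]-1,3-dioxolane | CCCCC[C@H](O[Si](C(C)C)(C(C)C)C(C)C)CCCCCC1OCCO1 | intermediate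
7 | (S)-7-(triisopropylsilyloxy)dodecanal | CCCCC[C@H](O[Si](C(C)C)(C(C)C)C(C)C)CCCCCC=O | intermediate
8 | methyl 3-hydroxy-5-methoxybenzoate | COC(=O)c1cc(O)cc(OC)c1 | starting material
9 | methyl 3-methoxy-5-(triisopropylsilyloxy)benzoate | COC(=O)c1cc(OC)cc(O[Si](C(C)C)(C(C)C)C(C)C)c1 | intermediate
10 | [3-methoxy-5-(triisopropylsilyloxy)phenyl]methanol | COc1cc(CO)cc(O[Si](C(C)C)(C(C)C)C(C)C)c1 | intermediate
11 | [3-(bromomethyl)-5-methoxyphenoxy]triisopropylsilane | COc1cc(CBr)cc(O[Si](C(C)C)(C(C)C)C(C)C)c1 | intermediate
12 | 3-methoxy-5-(triisopropylsilyloxy)benzylzinc bromide | COc1cc(C[Zn]Br)cc(O[Si](C(C)C)(C(C)C)C(C)C)c1 | intermediate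
13 | acetyl bromide | CC(=O)Br | starting material
14 | (7S)-1-bromo-7-(triisopropylsilyloxy)dodecyl acetate (both C1 epimers) | CCCCC[C@H](O[Si](C(C)C)(C(C)C)C(C)C)CCCCCC(Br)OC(C)=O | intermediate (not isolated)
15 | (2R,8S)-1-[3-methoxy-5-(triisopropylsilyloxy)phenyl]-8-(triisopropylsilyloxy)tridecan-2-yl acetate | CCCCC[C@H](O[Si](C(C)C)(C(C)C)C(C)C)CCCCC[C@H](Cc1cc(O[Si](C(C)C)(C(C)C)C(C)C)cc(OC)c1)OC(C)=O | intermediate
16 | (2R,8S)-8-hydroxy-1-(3-hydroxy-5-methoxyphenyl)tridecan-2-yl acetate | CCCCC[C@H](O)CCCCC[C@H](Cc1cc(O)cc(OC)c1)OC(C)=O | target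

**Step count.** Total: 10 steps. Longest linear sequence: 6 steps (steps 1–4, 9, 10; the arene branch, steps 5–8, 9, 10, is equally long).

**Steps most likely to fail**

1. Step 9 (proposed new method). The uncatalysed ionic substitution of the bromoacetate by the benzylzinc reagent may outrun the nickel cycle, the zinc reagent may be acylated, or facial discrimination at nickel may be weak with a benzylic partner. Any loss of control at C2 cannot be repaired later, because the epimers differ only at remote centres and should not be separable. The fallback uses known reactions only, sets out from aldehyde 7 and comes back at 15.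
   - Corey–Chaykovsky methylenation of 7 (trimethylsulfonium iodide, n-BuLi, THF, −10 °C → rt) should give 2-[(6S)-6-(triisopropylsilyloxy)undecyl]oxirane F1 as both epimers at the oxirane carbon.
   - Hydrolytic kinetic resolution with (R,R)-(salen)Co(OAc) [salen = N,N'-bis(3,5-di-tert-butylsalicylidene)-1,2-cyclohexanediamine] and 0.55 equiv water is expected to consume the 2S epimer as its diol and leave (2R)-2-[(6S)-6-(triisopropylsilyloxy)undecyl]oxirane F2.
   - Commercial 3-bromo-5-methoxyphenol is silylated (TIPSCl, imidazole, DMF) to (3-bromo-5-methoxyphenoxy)triisopropylsilane F3, and Mg turnings in THF convert it to 3-methoxy-5-(triisopropylsilyloxy)phenylmagnesium bromide F4.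
   - With CuI (10 mol%) at −30 → 0 °C, F4 opens F2 at its CH2 terminus with retention at C2 to give (2R,8S)-1-[3-methoxy-5-(triisopropylsilyloxy)phenyl]-8-(triisopropylsilyloxy)tridecan-2-ol F5.
   - Acetylation (Ac2O, pyridine, DMAP) gives 15.
   - The resolution sacrifices half of the oxirane, but the sequence also supplies a reference sample of 15 of secure configuration.

2. Step 8. Wurtz-type homocoupling during zinc insertion into the reactive benzylic bromide may consume the halide and leave a low titre. The fallback sets out from alcohol 10 and comes back at 15.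
   - 10 is converted (MsCl, Et3N, CH2Cl2, then LiCl, DMF) to [3-(chloromethyl)-5-methoxyphenoxy]triisopropylsilane F6.
   - Zn dust and LiCl in THF at rt insert into the C–Cl bond, which is too sluggish an electrophile to be attacked by the organozinc already formed, giving 3-methoxy-5-(triisopropylsilyloxy)benzylzinc chloride F7.
   - F7 replaces 12 in step 9, and the route is rejoined at 15.

3. Step 3. Double-bond migration at the allylic-ether stage of the hydrogenation would erode the carbinol configuration through an enol ether, and hydrogenolysis of the propargylic or allylic C–O bond would remove the oxygen. The fallback sets out from 2 and comes back at 6. It bypasses steps 2 and 3 by making the chain bond through an alkyl–alkyl Suzuki–Miyaura coupling.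
   - Semihydrogenation of 2 (H2, Pd/CaCO3 poisoned with Pb(OAc)2, quinoline, hexane) should give (S)-triisopropyl(oct-1-en-3-yloxy)silane F8.
   - Anti-Markovnikov hydroboration with 9-BBN in THF gives 9-[(3R)-3-(triisopropylsilyloxy)octyl]-9-borabicyclo[3.3.1]nonane F9 (descriptor changed by CIP priority only, geometry unchanged).
   - F9 is coupled with bromide 3 (Pd(OAc)2, PCy3, K3PO4·H2O, THF, rt) to give 6 directly, the stereocentre never lying next to a metal-bound π system under hydrogen.

**Further compounds**

F1 | step 9 | 2-[(6S)-6-(triisopropylsilyloxy)undecyl]oxirane (both epimers at the oxirane carbon) | CCCCC[C@H](O[Si](C(C)C)(C(C)C)C(C)C)CCCCCC1CO1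
F2 | step 9 | (2R)-2-[(6S)-6-(triisopropylsilyloxy)undecyl]oxirane | CCCCC[C@H](O[Si](C(C)C)(C(C)C)C(C)C)CCCCC[C@@H]1CO1
F3 | step 9 | (3-bromo-5-methoxyphenoxy)triisopropylsilane | COc1cc(Br)cc(O[Si](C(C)C)(C(C)C)C(C)C)c1
F4 | step 9 | 3-methoxy-5-(triisopropylsilyloxy)phenylmagnesium bromide | COc1cc([Mg]Br)cc(O[Si](C(C)C)(C(C)C)C(C)C)c1
F5 | step 9 | (2R,8S)-1-[3-methoxy-5-(triisopropylsilyloxy)phenyl]-8-(triisopropylsilyloxy)tridecan-2-ol | CCCCC[C@H](O[Si](C(C)C)(C(C)C)C(C)C)CCCCC[C@H](Cc1cc(O[Si](C(C)C)(C(C)C)C(C)C)cc(OC)c1)O
F6 | step 8 | [3-(chloromethyl)-5-methoxyphenoxy]triisopropylsilane | COc1cc(CCl)cc(O[Si](C(C)C)(C(C)C)C(C)C)c1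
F7 | step 8 | 3-methoxy-5-(triisopropylsilyloxy)benzylzinc chloride | COc1cc(C[Zn]Cl)cc(O[Si](C(C)C)(C(C)C)C(C)C)c1
F8 | step 3 | (S)-triisopropyl(oct-1-en-3-yloxy)silane | CCCCC[C@H](O[Si](C(C)C)(C(C)C)C(C)C)C=C
F9 | step 3 | 9-[(3R)-3-(triisopropylsilyloxy)octyl]-9-borabicyclo[3.3.1]nonane | CCCCC[C@H](O[Si](C(C)C)(C(C)C)C(C)C)CCB1C2CCCC1CCC2
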